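**Outline**

- Retrosynthetic cuts: the O4'–benzyl bond; ring A at C4a–C5 (reverse of a cyclobutenone ring expansion); the C8–C8a bond (cyclobutenone carbinol carbon to pyranone C6); ring C at O1–C8a and C2–C3.
- Forward order: ring B is bought as 2,3-dimethoxyphenol and turned into an aroyl chloride; ring C is built as a free 2-aryl-4-pyranone; a semisquarate-derived cyclobutenone is attached at pyranone C6; ring A is closed last by thermal ring expansion; debenzylation ends the route.
- Enabling feature: C5(OH)–C6(H)–C7(OMe)–C8(OMe) of ring A is the C1(=O)–C2(H)–C3(OMe)–C4(OMe) array of a 3,4-dimethoxycyclobutenone, and the C4a=C8a bond is the enol-ether-like C5=C6 bond of the ring C pyranone.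
- Stereochemistry: the target has no stereocentre; the one carbinol stereocentre on the way is racemic and becomes aromatic C8.

Key step: step 10

Remark: flavone numbering (O1, C2–C4, C4a, C5–C8, C8a, ring B primed) is used throughout; diketone 9 is drawn in its keto form although the enol should dominate.

**Route**

Step 1
Reactants: 1 2,3-dimethoxyphenol
Product: 2 4-bromo-2,3-dimethoxyphenol
Conditions: NBS (1.0 equiv), MeCN, −20 → 0 °C
Reagents that add atoms: N-bromosuccinimide, O=C1CCC(=O)N1Br
Why: Electrophilic aromatic bromination in a polar solvent should go para to the free hydroxyl, the strongest donor on the ring, and one equivalent at low temperature should limit dibromination.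

Step 2
Reactants: 2 4-bromo-2,3-dimethoxyphenol
Product: 3 1-(benzyloxy)-4-bromo-2,3-dimethoxybenzene
Conditions: BnBr, K2CO3, DMF, rt
Reagents that add atoms: benzyl bromide, BrCc1ccccc1
Why: Williamson etherification of the phenoxide with a reactive benzylic halide is routine and installs a group that survives organolithium, acid and heat and leaves by hydrogenolysis at the end.

Step 3
Reactants: 3 1-(benzyloxy)-4-bromo-2,3-dimethoxybenzene
Product: 5 4-(benzyloxy)-2,3-dimethoxybenzoic acid, via aryllithium 4 (not isolated)
Conditions: n-BuLi, THF, −78 °C; CO2 (dry gas), −78 °C → rt; 1 M HCl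
Reagents that add atoms: carbon dioxide, O=C=O
Why: Bromine–lithium exchange at −78 °C is much faster than deprotonation of the benzylic ether, and carboxylation of the methoxy-stabilized aryllithium should give the acid after acidification.

Step 4
Reactants: 5 4-(benzyloxy)-2,3-dimethoxybenzoic acid
Product: 6 4-(benzyloxy)-2,3-dimethoxybenzoyl chloride
Conditions: (COCl)2, DMF (cat.), CH2Cl2, 0 °C → rt; used crude
Reagents that add atoms: oxalyl chloride, O=C(Cl)C(Cl)=O
Why: Acid chloride formation through the Vilsmeier-type chloroiminium catalyst runs under mild conditions that the benzyl and methyl ethers tolerate.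

Step 5
Reactants: 6 4-(benzyloxy)-2,3-dimethoxybenzoyl chloride; 7 (E)-4-methoxybut-3-en-2-one
Product: 9 (4E)-1-[4-(benzyloxy)-2,3-dimethoxyphenyl]-5-methoxypent-4-ene-1,3-dione, via lithium dienolate 8 (not isolated)
Conditions: 7 (2 equiv), LiN(SiMe3)2 (2 equiv), THF, −78 °C; then 6 (1 equiv), −78 °C; sat. aq. NH4Cl
Reagents that add atoms: none
Why: Claisen-type C-acylation of the kinetic methyl-side lithium enolate by the aroyl chloride should give the 1,3-diketone, with the second equivalent of enolate taking up the acidic proton of the product so that double acylation is avoided.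

Step 6
Reactants: 9 (4E)-1-[4-(benzyloxy)-2,3-dimethoxyphenyl]-5-methoxypent-4-ene-1,3-dione
Product: 10 2-[4-(benzyloxy)-2,3-dimethoxyphenyl]-4H-pyran-4-one
Conditions: CF3CO2H (2–3 equiv), CH2Cl2, rt
Reagents that add atoms: none
Why: Acid-promoted 6-endo oxa-Michael addition of the enol oxygen to the β-methoxy enone followed by loss of methanol (addition–elimination) should close ring C as the 4-pyranone, and the alkene geometry is irrelevant because the terminal carbon passes through an sp3 acetal.

Step 7
Reactants: 11 dimethyl squarate (3,4-dimethoxycyclobut-3-ene-1,2-dione)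
Product: 13 3-methoxycyclobut-3-ene-1,2-dione (methyl semisquarate), via carbinol 12 (not isolated)
Conditions: LiAlH(OtBu)3 (1.05 equiv), THF, −78 → −20 °C; cold 1 M HCl quench; crude 12, conc. aq. HCl (cat.), CH2Cl2, rt; used fresh
Reagents that add atoms: water, O
Why: The bulky hydride should reduce only one vinylogous ester carbonyl, and acid then ionizes the allylic carbinol to a methoxy-stabilized cation that is hydrated and loses methanol (allylic transposition), as known for dialkyl squarates.

Step 8
Reactants: 10 2-[4-(benzyloxy)-2,3-dimethoxyphenyl]-4H-pyran-4-one; 13 3-methoxycyclobut-3-ene-1,2-dione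
Product: 15 racemic 2-[4-(benzyloxy)-2,3-dimethoxyphenyl]-6-(1-hydroxy-2-methoxy-4-oxocyclobut-2-en-1-yl)-4H-pyran-4-one, via 6-lithiopyranone 14 (not isolated)
Conditions: lithium 2,2,6,6-tetramethylpiperidide (1.05 equiv, preformed from 2,2,6,6-tetramethylpiperidine and n-BuLi), THF, −78 °C, 15 min; cannulated into 13 (1.3 equiv), THF, −78 °C; sat. aq. NH4Cl at −78 °C
Reagents that add atoms: none
Why: The hindered, non-nucleophilic amide should remove the most acidic sp2 hydrogen, the one on C6 next to the ring oxygen (as in C2 metalation of chromones with tetramethylpiperidide bases), and the vinyllithium should then add 1,2 to the semisquarate carbonyl bonded to the methoxy-bearing carbon, which is not part of the vinylogous ester and is the more electrophilic one; the carbinol centre forms without control and is racemic.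

Step 9
Reactants: 15 racemic 2-[4-(benzyloxy)-2,3-dimethoxyphenyl]-6-(1-hydroxy-2-methoxy-4-oxocyclobut-2-en-1-yl)-4H-pyran-4-one
Product: 16 racemic 2-[4-(benzyloxy)-2,3-dimethoxyphenyl]-6-(1,2-dimethoxy-4-oxocyclobut-2-en-1-yl)-4H-pyran-4-one
Conditions: MeI (excess), Ag2O, 4 Å molecular sieves, MeCN, rt, dark
Reagents that add atoms: iodomethane, CI
Why: Purdie-type methylation with Ag2O and MeI etherifies the tertiary carbinol without a free alkoxide that could fragment the strained ring, and the soft electrophile should leave the pyranone carbonyl oxygen unmethylated.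

Step 10
Reactants: 16 racemic 2-[4-(benzyloxy)-2,3-dimethoxyphenyl]-6-(1,2-dimethoxy-4-oxocyclobut-2-en-1-yl)-4H-pyran-4-one
Product: 19 2-[4-(benzyloxy)-2,3-dimethoxyphenyl]-5-hydroxy-7,8-dimethoxy-4H-chromen-4-one, via dienylketene 17 (not isolated), via cyclohexadienone 18 (not isolated)
Conditions: toluene (0.01 M, degassed), 110 °C, argon; p-xylene, 138 °C if slow
Reagents that add atoms: none
Why: Heating should open the cyclobutenone by conrotatory 4π cleavage of the bond between the carbonyl carbon and the quaternary carbon, with the 4-methoxy donor rotating outward so that the pyranonyl group lies cis to the ketene in dienylketene 17. The ketene carbon (future C5) should then bond to pyranone C5 (future C4a) in a thermal disrotatory 6π electrocyclization that uses the C5=C6 bond of ring C as the third π component and closes the six-membered carbocyclic ring A as cyclohexadienone 18. Enolization of the C4a–H of 18, which sits between two carbonyls, gives the hydrogen-bonded 5-hydroxychromone irreversibly and drives the sequence. The closest known reaction type is the Moore rearrangement of 4-aryl-, 4-heteroaryl- and 4-(α-alkoxyalkenyl)-4-alkoxycyclobutenones to oxygenated phenols. No stereocentre survives, since the racemic quaternary carbon of 16 becomes aromatic C8 and the sp3 C4a of 18 is lost on enolization. The step needs inward rotation of the pyranonyl group, secured by the outward torquoselectivity of the alkoxy substituent, and a single closure site, secured because the pyranone carbon bonded to the four-membered ring has only one carbon neighbour (C5); dilution and exclusion of nucleophiles protect the ketene.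

Step 11
Reactants: 19 2-[4-(benzyloxy)-2,3-dimethoxyphenyl]-5-hydroxy-7,8-dimethoxy-4H-chromen-4-one
Product: 20 5-hydroxy-2-(4-hydroxy-2,3-dimethoxyphenyl)-7,8-dimethoxy-4H-chromen-4-one (5,4'-dihydroxy-7,8,2',3'-tetramethoxyflavone)
Conditions: H2 (1 atm), 10% Pd/C (palladium on carbon), EtOAc–MeOH, rt
Reagents that add atoms: none
Why: Hydrogenolysis of the aryl benzyl ether over palladium is fast at one atmosphere, whereas the conjugated chromone double bond and the aryl methyl ethers should remain untouched.

**Compound list**

1 | 2,3-dimethoxyphenol | COc1cccc(O)c1OC | starting material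
2 | 4-bromo-2,3-dimethoxyphenol | COc1c(Br)ccc(O)c1OC | intermediate
3 | 1-(benzyloxy)-4-bromo-2,3-dimethoxybenzene | COc1c(Br)ccc(OCc2ccccc2)c1OC | intermediate
4 | [4-(benzyloxy)-2,3-dimethoxyphenyl]lithium (formed in the flask) | [Li]c1ccc(OCc2ccccc2)c(OC)c1OC | intermediate
5 | 4-(benzyloxy)-2,3-dimethoxybenzoic acid | COc1c(C(=O)O)ccc(OCc2ccccc2)c1OC | intermediate
6 | 4-(benzyloxy)-2,3-dimethoxybenzoyl chloride | COc1c(C(Cl)=O)ccc(OCc2ccccc2)c1OC | intermediate
7 | (E)-4-methoxybut-3-en-2-one | CO/C=C/C(C)=O | starting material
8 | lithium (3E)-4-methoxybuta-1,3-dien-2-olate (formed in the flask) | [Li]OC(=C)/C=C/OC | intermediate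
9 | (4E)-1-[4-(benzyloxy)-2,3-dimethoxyphenyl]-5-methoxypent-4-ene-1,3-dione | COc1c(C(=O)CC(=O)/C=C/OC)ccc(OCc2ccccc2)c1OC | intermediate
10 | 2-[4-(benzyloxy)-2,3-dimethoxyphenyl]-4H-pyran-4-one | COc1c(-c2cc(=O)cco2)ccc(OCc2ccccc2)c1OC | intermediate
11 | dimethyl squarate | COC1=C(OC)C(=O)C1=O | starting material
12 | racemic 4-hydroxy-2,3-dimethoxycyclobut-2-en-1-one (formed in the flask) | COC1=C(OC)C(=O)C1O | intermediate
13 | 3-methoxycyclobut-3-ene-1,2-dione (methyl semisquarate) | COC1=CC(=O)C1=O | intermediate
14 | {6-[4-(benzyloxy)-2,3-dimethoxyphenyl]-4-oxo-4H-pyran-2-yl}lithium (formed in the flask) | [Li]c1cc(=O)cc(-c2ccc(OCc3ccccc3)c(OC)c2OC)o1 | intermediate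
15 | racemic 2-[4-(benzyloxy)-2,3-dimethoxyphenyl]-6-(1-hydroxy-2-methoxy-4-oxocyclobut-2-en-1-yl)-4H-pyran-4-one | COC1=CC(=O)C1(O)c1cc(=O)cc(-c2ccc(OCc3ccccc3)c(OC)c2OC)o1 | intermediate
16 | racemic 2-[4-(benzyloxy)-2,3-dimethoxyphenyl]-6-(1,2-dimethoxy-4-oxocyclobut-2-en-1-yl)-4H-pyran-4-one | COC1=CC(=O)C1(OC)c1cc(=O)cc(-c2ccc(OCc3ccccc3)c(OC)c2OC)o1 | intermediate
17 | dienylketene with the pyranonyl group cis to the ketene-bearing carbon (formed in the flask) | O=C=C/C(OC)=C(OC)\c1cc(=O)cc(-c2ccc(OCc3ccccc3)c(OC)c2OC)o1 | intermediate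
18 | racemic 2-[4-(benzyloxy)-2,3-dimethoxyphenyl]-7,8-dimethoxy-4aH-chromene-4,5-dione (formed in the flask) | COC1=CC(=O)C2C(=O)C=C(-c3ccc(OCc4ccccc4)c(OC)c3OC)OC2=C1OC | intermediate
19 | 2-[4-(benzyloxy)-2,3-dimethoxyphenyl]-5-hydroxy-7,8-dimethoxy-4H-chromen-4-one | COc1cc(O)c2c(=O)cc(-c3ccc(OCc4ccccc4)c(OC)c3OC)oc2c1OC | intermediate
20 | 5-hydroxy-2-(4-hydroxy-2,3-dimethoxyphenyl)-7,8-dimethoxy-4H-chromen-4-one | COc1cc(O)c2c(=O)cc(-c3ccc(O)c(OC)c3OC)oc2c1OC | target

**Step count**

Total: 11 steps. Longest linear sequence: 10 steps (steps 1–6 and 8–11 from 2,3-dimethoxyphenol); the semisquarate branch adds step 7.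

**Steps most likely to fail**

Step 8. Deprotonation may occur next to the carbonyl (C3 or C5) instead of at C6, the lithiated pyranone may add to unreacted pyranone or open its ring, and the nucleophile may attack the methoxy-bearing carbon of the semisquarate in an addition–elimination. The fallback sets out from 10 and separates regioselective metalation from carbonyl addition. Zincation at C6 with TMPZnCl·LiCl in THF at room temperature and quenching with I2 should give 2-[4-(benzyloxy)-2,3-dimethoxyphenyl]-6-iodo-4H-pyran-4-one F1. Iodine–magnesium exchange with i-PrMgCl·LiCl at −40 °C should give {6-[4-(benzyloxy)-2,3-dimethoxyphenyl]-4-oxo-4H-pyran-2-yl}magnesium chloride F2, a less basic and more persistent nucleophile. Its addition to 13 at −78 °C rejoins the route at 15.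

Step 10. The electron-poor pyranone double bond may be slow to take part in the 6π closure, so that the dienylketene reverts, oligomerizes or is trapped by adventitious nucleophiles. The fallback builds the chromone by the Baker–Venkataraman route and sets out from 6. Acylation of the known 1-(2-hydroxy-3,4,6-trimethoxyphenyl)ethanone F3 in pyridine should give 2-acetyl-3,5,6-trimethoxyphenyl 4-(benzyloxy)-2,3-dimethoxybenzoate F4. KOH in pyridine should rearrange it to 1-[4-(benzyloxy)-2,3-dimethoxyphenyl]-3-(2-hydroxy-3,4,6-trimethoxyphenyl)propane-1,3-dione F5. Cyclodehydration in AcOH with catalytic H2SO4 should give 2-[4-(benzyloxy)-2,3-dimethoxyphenyl]-5,7,8-trimethoxy-4H-chromen-4-one F6. BCl3 in CH2Cl2 at −78 → 0 °C should then cleave the chelation-activated 5-O-methyl group and the benzyl ether together, so the fallback rejoins the route at the target 20.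

Step 9. Etherification of the hindered tertiary carbinol may be slow and may be overtaken by ring fragmentation or by alkylation elsewhere. The fallback sets out from 15 and moves the methylation behind the ring expansion. Thermolysis of 15 in degassed toluene at 110 °C under argon should give the hydroquinone 2-[4-(benzyloxy)-2,3-dimethoxyphenyl]-5,8-dihydroxy-7-methoxy-4H-chromen-4-one F7. Methylation with MeI and K2CO3 (one equivalent) in acetone under argon should take place only at the non-chelated 8-hydroxyl, since the 5-hydroxyl is tied up in the hydrogen bond to the carbonyl, and rejoins the route at 19.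

**Further compounds**

F1 | step 8 | 2-[4-(benzyloxy)-2,3-dimethoxyphenyl]-6-iodo-4H-pyran-4-one | Ic1cc(=O)cc(-c2ccc(OCc3ccccc3)c(OC)c2OC)o1
F2 | step 8 | {6-[4-(benzyloxy)-2,3-dimethoxyphenyl]-4-oxo-4H-pyran-2-yl}magnesium chloride | Cl[Mg]c1cc(=O)cc(-c2ccc(OCc3ccccc3)c(OC)c2OC)o1
F3 | step 10 | 1-(2-hydroxy-3,4,6-trimethoxyphenyl)ethanone | CC(=O)c1c(O)c(OC)c(OC)cc1OC
F4 | step 10 | 2-acetyl-3,5,6-trimethoxyphenyl 4-(benzyloxy)-2,3-dimethoxybenzoate | CC(=O)c1c(OC)cc(OC)c(OC)c1OC(=O)c1ccc(OCc2ccccc2)c(OC)c1OC
F5 | step 10 | 1-[4-(benzyloxy)-2,3-dimethoxyphenyl]-3-(2-hydroxy-3,4,6-trimethoxyphenyl)propane-1,3-dione | COc1cc(OC)c(OC)c(O)c1C(=O)CC(=O)c1ccc(OCc2ccccc2)c(OC)c1OC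
F6 | step 10 | 2-[4-(benzyloxy)-2,3-dimethoxyphenyl]-5,7,8-trimethoxy-4H-chromen-4-one | COc1cc(OC)c2c(=O)cc(-c3ccc(OCc4ccccc4)c(OC)c3OC)oc2c1OC
F7 | step 9 | 2-[4-(benzyloxy)-2,3-dimethoxyphenyl]-5,8-dihydroxy-7-methoxy-4H-chromen-4-one | COc1cc(O)c2c(=O)cc(-c3ccc(OCc4ccccc4)c(OC)c3OC)oc2c1O
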